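## Retrosynthetic overview

- **Feature:** C3 (OAc) and C5 (OH) of the heptane chain are both R, and each carries the same 2-(4-hydroxyphenyl)ethyl arm. Without its acetyl group the target is a C2-symmetric anti-1,3-diol in which O3 and O5 are homotopic, so one acetyl group on either oxygen gives the same molecule.
- **Disconnections:** the O-acetyl bond is cut first, through a cyclic orthoacetate bridging O3 and O5. The C3-H and C5-H bonds come next, from one double asymmetric hydrogenation of the achiral 3,5-diketone. C1-C2 and C6-C7 are last, from two terminal alkylations of acetylacetone dianions with 4-benzyloxybenzyl chloride.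
- **Rings:** both benzene rings are bought and no ring of the target is built. The only ring made is a temporary 1,3-dioxane orthoester, closed in step 4 and opened in step 5.
- **Protection:** both phenols travel as benzyl ethers from the first step and are freed last by neutral hydrogenolysis.

Key step: step 3

Remark: positions follow the heptane chain (C3 bears OAc, C5 bears OH). The pairing (R)-BINAP to (R,R) is taken by analogy with acetylacetone and should be confirmed on the diol of step 3 (sign of rotation, Mosher esters). If it proves opposite, (S)-BINAP is used with no other change.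

## Route

Step 1
Reactants: 1 acetylacetone (pentane-2,4-dione); 2 4-benzyloxybenzyl chloride
Product: 4 6-(4-benzyloxyphenyl)hexane-2,4-dione, via acetylacetone dianion 3 (not isolated)
Conditions: NaH (1.1 equiv), THF, 0 °C; n-BuLi (1.05 equiv), 0 °C; 2 (0.95 equiv), 0 °C to rt; 1 M HCl
Reagents that add atoms: none
Why: γ-Alkylation of a β-diketone dianion: the terminal carbanion of 3 is much more nucleophilic than the delocalised central position, so SN2 attack on the activated benzylic chloride should occur at the methyl terminus only (C1-C2 bond), and a slight deficit of 2 keeps the resulting monoanion from reacting again.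

Step 2
Reactants: 4 6-(4-benzyloxyphenyl)hexane-2,4-dione; 2 4-benzyloxybenzyl chloride
Product: 6 1,7-bis(4-benzyloxyphenyl)heptane-3,5-dione, via hexanedione dianion 5 (not isolated)
Conditions: NaH (1.1 equiv), THF, 0 °C; n-BuLi (1.05 equiv), 0 °C; 2 (1.0 equiv), 0 °C to rt; 1 M HCl; recrystallise
Reagents that add atoms: none
Why: Second β-diketone dianion γ-alkylation: once NaH has removed the central proton, n-BuLi should deprotonate the free methyl group rather than the substituted methylene, because the primary carbanion is both more accessible and more stable, and its SN2 reaction with 2 forms the C6-C7 bond of the symmetric chain.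

Step 3
Reactants: 6 1,7-bis(4-benzyloxyphenyl)heptane-3,5-dione
Product: 8 (3R,5R)-1,7-bis(4-benzyloxyphenyl)heptane-3,5-diol, via (5R)-hydroxy ketone 7 (not isolated)
Conditions: RuCl2[(R)-BINAP] precatalyst (0.5-1 mol %), H2 (about 80 atm), MeOH-CH2Cl2, 50 °C; recrystallise
Reagents that add atoms: none
Why: Noyori asymmetric hydrogenation of a β-diketone: the Ru(II) hydride formed from the precatalyst and H2 binds 6 as an O,O-chelate and passes hydride to the carbonyl face left open by the P-phenyl quadrants of (R)-BINAP, which should give the (5R)-hydroxy ketone 7. In 7 the new hydroxyl and the remaining ketone chelate the same catalyst, so the second hydride transfer is again catalyst-controlled, is matched with the 1,3-anti preference of a hydroxyl-directed reduction, and sets the second centre R as well. The closest known case is the Ru-BINAP hydrogenation of acetylacetone, where the (R)-ligand gives (R,R)-pentane-2,4-diol; changing CH3 to CH2CH2Ar leaves the CIP order O > inner CH2 > outer chain > H unchanged, so the descriptor carries over. No ring is closed; only the C3-H and C5-H bonds and the two O-H bonds are formed. The step needs face selectivity at each carbonyl and anti selectivity overall, and the substrate favours both because it is achiral, symmetric, strongly chelating and flanked only by CH2 groups, while its arenes and aryl benzyl ethers are inert to the homogeneous Ru catalyst. Because both reductions share one facial preference, molecules reduced the wrong way the first time should end mostly as the meso diol, which crystallisation removes, so the ee of the anti diol should exceed that of a single reduction.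

Step 4
Reactants: 8 (3R,5R)-1,7-bis(4-benzyloxyphenyl)heptane-3,5-diol; 9 trimethyl orthoacetate
Product: 10 (4R,6R)-4,6-bis[2-(4-benzyloxyphenyl)ethyl]-2-methoxy-2-methyl-1,3-dioxane
Conditions: 9 (3 equiv), PPTS (5 mol %), CH2Cl2, rt; concentrate (removes MeOH and excess 9); used crude
Reagents that add atoms: none
Why: Acid-catalysed orthoester exchange: both hydroxyls displace methanol from 9 through dialkoxycarbenium ions, the second displacement being a six-membered ring closure, the C3-O and C5-O bonds are never broken, and because the diol is C2-symmetric the orthoester carbon is not a stereocentre, so one compound should form.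

Step 5
Reactants: 10 (4R,6R)-4,6-bis[2-(4-benzyloxyphenyl)ethyl]-2-methoxy-2-methyl-1,3-dioxane
Product: 11 (3R,5R)-1,7-bis(4-benzyloxyphenyl)-5-hydroxyheptan-3-yl acetate
Conditions: AcOH-H2O (4:1), THF, 0 °C to rt
Reagents that add atoms: water, O
Why: Mild acid hydrolysis of a cyclic orthoester: loss of methanol gives the 1,3-dioxan-2-ylium ion, water adds, and the hemiorthoester collapses by cleaving one ring O-C(orthoester) bond to a hydroxy acetate carrying exactly one acetyl group, both directions of opening being equivalent because O3 and O5 are homotopic.

Step 6
Reactants: 11 (3R,5R)-1,7-bis(4-benzyloxyphenyl)-5-hydroxyheptan-3-yl acetate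
Product: 12 (3R,5R)-5-hydroxy-1,7-bis(4-hydroxyphenyl)heptan-3-yl acetate (target CNP0132544.1)
Conditions: H2 (1 atm), 10% Pd/C, EtOAc, rt
Reagents that add atoms: none
Why: Neutral catalytic hydrogenolysis of the two aryl benzyl ethers frees both phenols, while the secondary acetate, the carbinol and the two non-benzylic stereocentres should be untouched, and any 1,3 O-to-O acetyl shift would only regenerate the same molecule.

## Compound list

1 | acetylacetone (pentane-2,4-dione) | CC(=O)CC(C)=O | starting material
2 | 4-benzyloxybenzyl chloride | ClCc1ccc(OCc2ccccc2)cc1 | starting material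
3 | sodium lithium 1,3-dianion of pentane-2,4-dione | [Na+].[Li+].[CH2-]C(=O)[CH-]C(C)=O | intermediate
4 | 6-(4-benzyloxyphenyl)hexane-2,4-dione | CC(=O)CC(=O)CCc1ccc(OCc2ccccc2)cc1 | intermediate
5 | sodium lithium 1,3-dianion of 6-(4-benzyloxyphenyl)hexane-2,4-dione | [Na+].[Li+].[CH2-]C(=O)[CH-]C(=O)CCc1ccc(OCc2ccccc2)cc1 | intermediate
6 | 1,7-bis(4-benzyloxyphenyl)heptane-3,5-dione | O=C(CCc1ccc(OCc2ccccc2)cc1)CC(=O)CCc1ccc(OCc2ccccc2)cc1 | intermediate
7 | (5R)-1,7-bis(4-benzyloxyphenyl)-5-hydroxyheptan-3-one | O=C(CCc1ccc(OCc2ccccc2)cc1)C[C@H](O)CCc1ccc(OCc2ccccc2)cc1 | intermediate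
8 | (3R,5R)-1,7-bis(4-benzyloxyphenyl)heptane-3,5-diol | O[C@H](CCc1ccc(OCc2ccccc2)cc1)C[C@H](O)CCc1ccc(OCc2ccccc2)cc1 | intermediate
9 | trimethyl orthoacetate | COC(C)(OC)OC | starting material
10 | (4R,6R)-4,6-bis[2-(4-benzyloxyphenyl)ethyl]-2-methoxy-2-methyl-1,3-dioxane | COC1(C)O[C@H](CCc2ccc(OCc3ccccc3)cc2)C[C@@H](CCc2ccc(OCc3ccccc3)cc2)O1 | intermediate
11 | (3R,5R)-1,7-bis(4-benzyloxyphenyl)-5-hydroxyheptan-3-yl acetate | CC(=O)O[C@H](CCc1ccc(OCc2ccccc2)cc1)C[C@H](O)CCc1ccc(OCc2ccccc2)cc1 | intermediate
12 | (3R,5R)-5-hydroxy-1,7-bis(4-hydroxyphenyl)heptan-3-yl acetate | CC(=O)O[C@H](CCc1ccc(O)cc1)C[C@H](O)CCc1ccc(O)cc1 | target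

Total step count: 6
Longest linear sequence: 6 steps (1, 4, 6, 8, 10, 11, 12)

## Steps most likely to fail

**1. Step 3 (key step).**
- Risk: the lipophilic, poorly soluble diketone may be taken up slowly. The hydrogenation may stall after the first uptake of H2, or the anti selectivity of the second reduction may erode.
- Fallback (sets out from 7, comes back at 11): the hydrogenation of 6 is stopped on purpose after one equivalent of H2 (lower pressure, monitored uptake) and the (5R)-hydroxy ketone 7 is isolated.
- An Evans-Tishchenko reaction follows, with excess acetaldehyde (CC=O) and catalytic SmI2 in THF at about -10 °C. It passes the hemiacetal hydride intramolecularly to the C3 carbonyl through a samarium-chelated chair.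
- This should set the second centre 1,3-anti by substrate control and leave the acetyl group on O5 in the same operation. By the C2 relation the product is 11, so steps 4 and 5 drop out.
- The ee then rests on the first reduction alone and would be raised by recrystallising 11. No compound outside the list is made (F0).

**2. Step 2.**
- Risk: deprotonation at the substituted methylene may compete with the methyl group. Proton exchange between dianion 5 and the product enolate, and alkylation at the central carbon, may also occur. All of these lead to isomer mixtures that are hard to separate from 6.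
- Fallback (sets out from 1, comes back at 6, replaces steps 1 and 2): both outer C-C bonds are made as alkenes by the boron-templated double aldol condensation used for curcuminoids.
- Compound 1 is treated with commercial 4-benzyloxybenzaldehyde (O=Cc1ccc(OCc2ccccc2)cc1, 2 equiv), B2O3, B(On-Bu)3 and catalytic n-BuNH2 in warm EtOAc, then dilute HCl. Boron chelation of the enol blocks the central carbon, so only the methyl groups condense.
- The product should be (1E,6E)-1,7-bis(4-benzyloxyphenyl)hepta-1,6-diene-3,5-dione F1.
- The two enone C=C bonds are then saturated with H2 over Pd/C poisoned with 2,2'-bipyridyl (THF or EtOAc, rt). This catalyst system reduces alkenes while holding back hydrogenolysis of phenolic benzyl ethers, and should give 6.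

**3. Step 4.**
- Risk: the trans-4,6-disubstituted, 2,2-disubstituted dioxane must place one arm axial or adopt a twist-boat. The exchange may therefore stop at open-chain mixed orthoesters on one or both oxygens, and control over the number of acetyl groups delivered on hydrolysis would be lost.
- Fallback (sets out from 8, comes back at 11, replaces steps 4 and 5): tin-mediated monoacylation.
- Diol 8 and Bu2SnO (1 equiv) in toluene with azeotropic removal of water should give the stannylene acetal (4R,6R)-2,2-dibutyl-4,6-bis[2-(4-benzyloxyphenyl)ethyl]-1,3,2-dioxastanninane F2. Its long Sn-O bonds relieve the diaxial strain.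
- Acetyl chloride (CC(=O)Cl, 1 equiv) at 0 °C acylates one activated oxygen. The chlorostannyl ether left on the other oxygen is too weak a nucleophile to react again, and aqueous work-up frees that hydroxyl to give 11.

## Further compounds

F0 | step 3 | none | none
F1 | step 2 | (1E,6E)-1,7-bis(4-benzyloxyphenyl)hepta-1,6-diene-3,5-dione | O=C(/C=C/c1ccc(OCc2ccccc2)cc1)CC(=O)/C=C/c1ccc(OCc2ccccc2)cc1
F2 | step 4 | (4R,6R)-2,2-dibutyl-4,6-bis[2-(4-benzyloxyphenyl)ethyl]-1,3,2-dioxastanninane | CCCC[Sn]1(CCCC)O[C@H](CCc2ccc(OCc3ccccc3)cc2)C[C@@H](CCc2ccc(OCc3ccccc3)cc2)O1
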